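**Retrosynthetic overview**

1. The quinone of ring B is unmasked last: target 17 ⇐ tert-butyl ether 16 ⇐ p-methoxyphenol 15 (PhI(OAc)2). O-8 is put in as a tert-butyl ether by ortho-lithiation of chroman 11.
2. Ring C (pyran) is closed at C8a–O1 by Pd-catalysed etherification of primary alcohol 10 onto its aryl bromide. The C-2 oxygen comes from ozonolysis/reduction of an (E)-propenyl group.
3. Key disconnection C3–C1′: aromatic Claisen [3,3] rearrangement of the (S,E)-allyl aryl ether 6, which sets C-3 by 1,3-chirality transfer and delivers ring B as its phenol.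
4. 6 ⇐ aryl propargyl ether 3 + benzyl bromide 4 (hydrozirconation, Pd benzylation); 3 ⇐ (R)-but-3-yn-2-ol 1 + phenol 2 (Mitsunobu, inversion). Compound 1 is the only source of chirality.
5. Ring order: rings A and B are bought as arenes → ring C → quinone oxidation level of ring B.

Assumption: 1, 2 and 4 are bought as catalogue compounds; the route aims at the (3S) enantiomer drawn in the SMILES.

**Route**

Step 1
Reactants: 1 (R)-but-3-yn-2-ol; 2 2,3,4-trimethoxyphenol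
Product: 3 1-[(2S)-but-3-yn-2-yloxy]-2,3,4-trimethoxybenzene
Conditions: PPh3, DIAD, THF, 0 °C → rt
Reagents that add atoms: none
Why: Mitsunobu etherification is an SN2 displacement at the propargylic carbinol, so the (R)-alcohol gives the (S)-aryl ether with clean inversion and no SN2′ product.

Step 2
Reactants: 3 1-[(2S)-but-3-yn-2-yloxy]-2,3,4-trimethoxybenzene; 4 2-bromo-4,5-dimethoxybenzyl bromide
Product: 6 1-bromo-4,5-dimethoxy-2-[(2E,4S)-4-(2,3,4-trimethoxyphenoxy)pent-2-en-1-yl]benzene, via alkenylzirconocene 5 (not isolated)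
Conditions: Cp2Zr(H)Cl, THF, rt; then 4, Pd(PPh3)4 (5 mol %), ZnCl2 (0.3 equiv), rt
Reagents that add atoms: none
Why: syn-hydrozirconation puts zirconium on the terminal carbon to give the (E)-alkenyl metal, and Negishi-type cross-coupling at the benzylic C–Br (far more reactive than the aryl C–Br) gives the (E)-allyl aryl ether without touching the stereocentre.

Step 3
Reactants: 6 1-bromo-4,5-dimethoxy-2-[(2E,4S)-4-(2,3,4-trimethoxyphenoxy)pent-2-en-1-yl]benzene
Product: 8 {6-[(2R,3E)-1-(2-bromo-4,5-dimethoxyphenyl)pent-3-en-2-yl]-2,3,4-trimethoxyphenoxy}tri(propan-2-yl)silane, via phenol 7 (not isolated)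
Conditions: PhNEt2, 180 °C; then i-Pr3SiOTf, 0 °C → rt
Reagents that add atoms: triisopropylsilyl trifluoromethanesulfonate, CC(C)[Si](OS(=O)(=O)C(F)(F)F)(C(C)C)C(C)C
Why: the aromatic Claisen [3,3]-sigmatropic rearrangement goes suprafacially to the only free ortho position through a chair transition state with the methyl group equatorial, so the (S) C–O centre is transferred into the (R) C–C centre with an (E)-propenyl group, and the phenol is silylated in the same flask to stop abnormal Claisen and oxidation pathways.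

Step 4
Reactants: 8 {6-[(2R,3E)-1-(2-bromo-4,5-dimethoxyphenyl)pent-3-en-2-yl]-2,3,4-trimethoxyphenoxy}tri(propan-2-yl)silane
Product: 10 (2S)-3-(2-bromo-4,5-dimethoxyphenyl)-2-{3,4,5-trimethoxy-2-[tri(propan-2-yl)silyloxy]phenyl}propan-1-ol, via ozonide 9 (not isolated)
Conditions: O3, CH2Cl2, −78 °C (Sudan Red 7B end point); then NaBH4, EtOH, −78 → 0 °C
Reagents that add atoms: ozone, [O-][O+]=O
Why: ozonolysis of the only alkene followed by direct hydride reduction of the ozonide gives the primary alcohol without an epimerisable α-aryl aldehyde being left in solution (the change from R to S is only a change in CIP priorities).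

Step 5
Reactants: 10 (2S)-3-(2-bromo-4,5-dimethoxyphenyl)-2-{3,4,5-trimethoxy-2-[tri(propan-2-yl)silyloxy]phenyl}propan-1-ol
Product: 11 (3S)-6,7-dimethoxy-3-{3,4,5-trimethoxy-2-[tri(propan-2-yl)silyloxy]phenyl}-3,4-dihydro-2H-chromene
Conditions: Pd(OAc)2 (3 mol %), t-BuXPhos (6 mol %), Cs2CO3, toluene, 80 °C
Reagents that add atoms: none
Why: Buchwald-type intramolecular C–O coupling of the primary alcohol with the aryl bromide closes the six-membered pyran ring, the bulky phosphine suppresses β-hydride elimination, and the benzylic stereocentre is not acidic toward carbonate.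

Step 6
Reactants: 11 (3S)-6,7-dimethoxy-3-{3,4,5-trimethoxy-2-[tri(propan-2-yl)silyloxy]phenyl}-3,4-dihydro-2H-chromene
Product: 14 (3S)-8-tert-butoxy-6,7-dimethoxy-3-{3,4,5-trimethoxy-2-[tri(propan-2-yl)silyloxy]phenyl}-3,4-dihydro-2H-chromene, via aryllithium 12 (not isolated), via aryl Grignard reagent 13 (not isolated)
Conditions: n-BuLi, THF, 0 °C; MgBr2·OEt2, 0 °C; then PhCO3t-Bu, −40 → 0 °C
Reagents that add atoms: tert-butyl peroxybenzoate, CC(C)(C)OOC(=O)c1ccccc1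
Why: directed ortho-metalation takes the only C–H flanked by two oxygens (O-1 and 7-OMe), and Lawesson–Frisell tert-butoxylation of the derived aryl Grignard reagent installs the 8-oxygen already protected.

Step 7
Reactants: 14 (3S)-8-tert-butoxy-6,7-dimethoxy-3-{3,4,5-trimethoxy-2-[tri(propan-2-yl)silyloxy]phenyl}-3,4-dihydro-2H-chromene
Product: 15 6-[(3S)-8-tert-butoxy-6,7-dimethoxy-3,4-dihydro-2H-chromen-3-yl]-2,3,4-trimethoxyphenol
Conditions: Bu4NF, THF, 0 °C
Reagents that add atoms: none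
Why: fluoride desilylation cleaves only the aryl silyl ether, leaving the aryl tert-butyl and methyl ethers intact.

Step 8
Reactants: 15 6-[(3S)-8-tert-butoxy-6,7-dimethoxy-3,4-dihydro-2H-chromen-3-yl]-2,3,4-trimethoxyphenol
Product: 16 5-[(3S)-8-tert-butoxy-6,7-dimethoxy-3,4-dihydro-2H-chromen-3-yl]-2,3-dimethoxycyclohexa-2,5-diene-1,4-dione
Conditions: PhI(OAc)2, MeCN/H2O (2:1), 0 °C
Reagents that add atoms: water, O
Why: hypervalent-iodine oxidation of the p-methoxyphenol (water adds para, methanol is lost) gives the 2,3-dimethoxy-1,4-benzoquinone, while the fully etherified ring A carries no free phenol and is left alone.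

Step 9
Reactants: 16 5-[(3S)-8-tert-butoxy-6,7-dimethoxy-3,4-dihydro-2H-chromen-3-yl]-2,3-dimethoxycyclohexa-2,5-diene-1,4-dione
Product: 17 5-[(3S)-8-hydroxy-6,7-dimethoxy-3,4-dihydro-2H-chromen-3-yl]-2,3-dimethoxycyclohexa-2,5-diene-1,4-dione
Conditions: TFA, CH2Cl2, 0 °C
Reagents that add atoms: none
Why: acidolysis of the aryl tert-butyl ether (E1 loss of isobutene) frees the 8-OH under anhydrous acid that neither the quinone nor the C-3 stereocentre is sensitive to.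

**Compound list**

1 | (R)-but-3-yn-2-ol | C[C@@H](O)C#C | starting material
2 | 2,3,4-trimethoxyphenol | COc1ccc(O)c(OC)c1OC | starting material
3 | 1-[(2S)-but-3-yn-2-yloxy]-2,3,4-trimethoxybenzene | C[C@H](Oc1ccc(OC)c(OC)c1OC)C#C | intermediate
4 | 2-bromo-4,5-dimethoxybenzyl bromide | COc1cc(Br)c(CBr)cc1OC | starting material
5 | chlorobis(cyclopentadienyl)[(1E,3S)-3-(2,3,4-trimethoxyphenoxy)but-1-en-1-yl]zirconium (not isolated) | C[C@H](Oc1ccc(OC)c(OC)c1OC)/C=C/[Zr](Cl)(C1C=CC=C1)C1C=CC=C1 | intermediate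
6 | 1-bromo-4,5-dimethoxy-2-[(2E,4S)-4-(2,3,4-trimethoxyphenoxy)pent-2-en-1-yl]benzene | C[C@H](Oc1ccc(OC)c(OC)c1OC)/C=C/Cc1cc(OC)c(OC)cc1Br | intermediate
7 | 6-[(2R,3E)-1-(2-bromo-4,5-dimethoxyphenyl)pent-3-en-2-yl]-2,3,4-trimethoxyphenol (not isolated) | C/C=C/[C@@H](Cc1cc(OC)c(OC)cc1Br)c1cc(OC)c(OC)c(OC)c1O | intermediate
8 | {6-[(2R,3E)-1-(2-bromo-4,5-dimethoxyphenyl)pent-3-en-2-yl]-2,3,4-trimethoxyphenoxy}tri(propan-2-yl)silane | C/C=C/[C@@H](Cc1cc(OC)c(OC)cc1Br)c1cc(OC)c(OC)c(OC)c1O[Si](C(C)C)(C(C)C)C(C)C | intermediate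
9 | 3-[(1S)-2-(2-bromo-4,5-dimethoxyphenyl)-1-{3,4,5-trimethoxy-2-[tri(propan-2-yl)silyloxy]phenyl}ethyl]-5-methyl-1,2,4-trioxolane (ring diastereomers; not isolated) | CC1OC(OO1)[C@@H](Cc1cc(OC)c(OC)cc1Br)c1cc(OC)c(OC)c(OC)c1O[Si](C(C)C)(C(C)C)C(C)C | intermediate
10 | (2S)-3-(2-bromo-4,5-dimethoxyphenyl)-2-{3,4,5-trimethoxy-2-[tri(propan-2-yl)silyloxy]phenyl}propan-1-ol | OC[C@@H](Cc1cc(OC)c(OC)cc1Br)c1cc(OC)c(OC)c(OC)c1O[Si](C(C)C)(C(C)C)C(C)C | intermediate
11 | (3S)-6,7-dimethoxy-3-{3,4,5-trimethoxy-2-[tri(propan-2-yl)silyloxy]phenyl}-3,4-dihydro-2H-chromene | COc1cc([C@H]2COc3cc(OC)c(OC)cc3C2)c(O[Si](C(C)C)(C(C)C)C(C)C)c(OC)c1OC | intermediate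
12 | 8-lithio derivative of 11 (not isolated) | COc1cc([C@H]2COc3c([Li])c(OC)c(OC)cc3C2)c(O[Si](C(C)C)(C(C)C)C(C)C)c(OC)c1OC | intermediate
13 | 8-(bromomagnesio) derivative of 11 (not isolated) | COc1cc([C@H]2COc3c([Mg]Br)c(OC)c(OC)cc3C2)c(O[Si](C(C)C)(C(C)C)C(C)C)c(OC)c1OC | intermediate
14 | (3S)-8-tert-butoxy-6,7-dimethoxy-3-{3,4,5-trimethoxy-2-[tri(propan-2-yl)silyloxy]phenyl}-3,4-dihydro-2H-chromene | COc1cc([C@H]2COc3c(OC(C)(C)C)c(OC)c(OC)cc3C2)c(O[Si](C(C)C)(C(C)C)C(C)C)c(OC)c1OC | intermediate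
15 | 6-[(3S)-8-tert-butoxy-6,7-dimethoxy-3,4-dihydro-2H-chromen-3-yl]-2,3,4-trimethoxyphenol | COc1cc([C@H]2COc3c(OC(C)(C)C)c(OC)c(OC)cc3C2)c(O)c(OC)c1OC | intermediate
16 | 5-[(3S)-8-tert-butoxy-6,7-dimethoxy-3,4-dihydro-2H-chromen-3-yl]-2,3-dimethoxycyclohexa-2,5-diene-1,4-dione | COC1=C(OC)C(=O)C([C@H]2COc3c(OC(C)(C)C)c(OC)c(OC)cc3C2)=CC1=O | intermediate
17 | 5-[(3S)-8-hydroxy-6,7-dimethoxy-3,4-dihydro-2H-chromen-3-yl]-2,3-dimethoxycyclohexa-2,5-diene-1,4-dione | COC1=C(OC)C(=O)C([C@H]2COc3c(cc(OC)c(OC)c3O)C2)=CC1=O | target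

**Step count and risks**

Total steps: 9. Longest linear sequence: 9 (1 → 17; 2 and 4 enter as bought reagents).

Step 2 is at risk because zerovalent palladium can ionise the allylic aryl ether it has just made, and the alkenylzirconium coupling may be sluggish. The fallback reverses the order of bond formation, setting out from 1 and 4 and coming back at 6. Alcohol 1 is C-benzylated with 4 (CuI cat., Cs2CO3, NaI, MeCN, rt) to (2R)-5-(2-bromo-4,5-dimethoxyphenyl)pent-3-yn-2-ol F1. Hydroxyl-directed trans-hydroalumination with NaAlH2(OCH2CH2OMe)2 (THF, 0 °C) gives (2R,3E)-5-(2-bromo-4,5-dimethoxyphenyl)pent-3-en-2-ol F2. Mitsunobu etherification of F2 with 2 (PPh3, DIAD) then gives 6 with inversion.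

Step 4 is at risk because ozone may attack the two electron-rich arenes. The fallback cleaves the alkene without ozone, setting out from 8 and coming back at 10. Dihydroxylation (OsO4 cat., NMO, acetone/H2O) gives (4S)-5-(2-bromo-4,5-dimethoxyphenyl)-4-{3,4,5-trimethoxy-2-[tri(propan-2-yl)silyloxy]phenyl}pentane-2,3-diol F3. Cleavage with NaIO4 (pH 7 buffer, 0 °C) gives (2S)-3-(2-bromo-4,5-dimethoxyphenyl)-2-{3,4,5-trimethoxy-2-[tri(propan-2-yl)silyloxy]phenyl}propanal F4, which is reduced at once in the same flask with NaBH4 to 10.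

Step 6 is at risk because the doubly ortho-substituted aryl Grignard reagent may react poorly with the perester. The fallback splits oxygenation and protection and uses another protecting group, setting out from 11 and coming back at 17. Aryllithium 12 is hydroxylated with t-BuOOLi to (3S)-6,7-dimethoxy-3-{3,4,5-trimethoxy-2-[tri(propan-2-yl)silyloxy]phenyl}-3,4-dihydro-2H-chromen-8-ol F5, which is capped (MOMCl, i-Pr2NEt) as (3S)-6,7-dimethoxy-8-(methoxymethoxy)-3-{3,4,5-trimethoxy-2-[tri(propan-2-yl)silyloxy]phenyl}-3,4-dihydro-2H-chromene F6. Bu4NF gives 6-[(3S)-6,7-dimethoxy-8-(methoxymethoxy)-3,4-dihydro-2H-chromen-3-yl]-2,3,4-trimethoxyphenol F7. PhI(OAc)2 gives 5-[(3S)-6,7-dimethoxy-8-(methoxymethoxy)-3,4-dihydro-2H-chromen-3-yl]-2,3-dimethoxycyclohexa-2,5-diene-1,4-dione F8, and TFA in CH2Cl2 releases 17.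

**Further compounds**

F1 | step 2 | (2R)-5-(2-bromo-4,5-dimethoxyphenyl)pent-3-yn-2-ol | C[C@@H](O)C#CCc1cc(OC)c(OC)cc1Br
F2 | step 2 | (2R,3E)-5-(2-bromo-4,5-dimethoxyphenyl)pent-3-en-2-ol | C[C@@H](O)/C=C/Cc1cc(OC)c(OC)cc1Br
F3 | step 4 | (4S)-5-(2-bromo-4,5-dimethoxyphenyl)-4-{3,4,5-trimethoxy-2-[tri(propan-2-yl)silyloxy]phenyl}pentane-2,3-diol | CC(O)C(O)[C@@H](Cc1cc(OC)c(OC)cc1Br)c1cc(OC)c(OC)c(OC)c1O[Si](C(C)C)(C(C)C)C(C)C
F4 | step 4 | (2S)-3-(2-bromo-4,5-dimethoxyphenyl)-2-{3,4,5-trimethoxy-2-[tri(propan-2-yl)silyloxy]phenyl}propanal | O=C[C@@H](Cc1cc(OC)c(OC)cc1Br)c1cc(OC)c(OC)c(OC)c1O[Si](C(C)C)(C(C)C)C(C)C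
F5 | step 6 | (3S)-6,7-dimethoxy-3-{3,4,5-trimethoxy-2-[tri(propan-2-yl)silyloxy]phenyl}-3,4-dihydro-2H-chromen-8-ol | COc1cc([C@H]2COc3c(O)c(OC)c(OC)cc3C2)c(O[Si](C(C)C)(C(C)C)C(C)C)c(OC)c1OC
F6 | step 6 | (3S)-6,7-dimethoxy-8-(methoxymethoxy)-3-{3,4,5-trimethoxy-2-[tri(propan-2-yl)silyloxy]phenyl}-3,4-dihydro-2H-chromene | COc1cc([C@H]2COc3c(OCOC)c(OC)c(OC)cc3C2)c(O[Si](C(C)C)(C(C)C)C(C)C)c(OC)c1OC
F7 | step 6 | 6-[(3S)-6,7-dimethoxy-8-(methoxymethoxy)-3,4-dihydro-2H-chromen-3-yl]-2,3,4-trimethoxyphenol | COc1cc([C@H]2COc3c(OCOC)c(OC)c(OC)cc3C2)c(O)c(OC)c1OC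
F8 | step 6 | 5-[(3S)-6,7-dimethoxy-8-(methoxymethoxy)-3,4-dihydro-2H-chromen-3-yl]-2,3-dimethoxycyclohexa-2,5-diene-1,4-dione | COC1=C(OC)C(=O)C([C@H]2COc3c(OCOC)c(OC)c(OC)cc3C2)=CC1=O
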